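**Plan**

1. Numbering: piperidine N1, C2 (methyl), C3 (O-feruloyl), C6; side chain C1' to C12' with the ketone at C11'. The retrosynthesis cuts, in this order, the ester C3–O acyl bond, C1'–C2' (as an alkene, by cross-metathesis), N1–C6 (allylic amination), the alkene of the allylic carbonate (cross-metathesis) and C3–C4 (Grignard addition to a Weinreb amide).
2. Enabling feature: C1' to C10' carry no functional group, so a C1'=C2' vinyl group on C6 can stand for the chain. N1–C6 is then an allylic C–N bond that an allyl-iridium complex can form.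
3. Forward: the open chain from C2 to C2' is built from the L-alanine Weinreb amide, butenylmagnesium bromide and allyl methyl carbonate. The only ring, the piperidine, closes at N1–C6; the C2'–C12' chain and then the ferulate are joined afterwards.
4. Stereochemistry: C2 comes from L-alanine; C3 from a chelation-controlled ketone reduction (anti to nitrogen); C6 from the chiral iridium catalyst, which overrides the 2,6-cis preference of the ring. The E-cinnamate comes with ferulic acid.

Key step: step 6

Assumption: the (Sa,S,S) ligand is taken to be the enantiomer that places nitrogen on the C6 face leading to 6R; the ligand is defined by this outcome, and its mirror image would give the 2,6-cis epimer.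

**Route**

Step 1
Reactants: 1 Boc-L-alanine N-methoxy-N-methylamide; 2 but-3-enylmagnesium bromide (C4H7MgBr, solution in THF)
Product: 3 tert-butyl N-[(2S)-3-oxohept-6-en-2-yl]carbamate
Conditions: 2 (2.5 equiv), THF, −20 to 0 °C; sat. aq NH4Cl
Reagents that add atoms: none
Why: Weinreb ketone synthesis, in which the first equivalent of Grignard reagent removes the carbamate N–H (which also protects the C2 hydrogen from enolisation) and the second adds once to give a chelated adduct that releases the ketone only on quench, so C2 stays S and no tertiary alcohol should form.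

Step 2
Reactants: 3 tert-butyl N-[(2S)-3-oxohept-6-en-2-yl]carbamate
Product: 4 tert-butyl N-[(2S,3R)-3-hydroxyhept-6-en-2-yl]carbamate
Conditions: LiAlH(OtBu)3 (2.5 equiv), EtOH, −78 °C; 10% aq citric acid
Reagents that add atoms: none
Why: Chelation-controlled (Cram chelate) hydride reduction of an N-carbamoyl α-amino ketone, with hydride delivered to the face bearing the C2 hydrogen, is the established way to the anti amino alcohol and should set C3 as R.

Step 3
Reactants: 4 tert-butyl N-[(2S,3R)-3-hydroxyhept-6-en-2-yl]carbamate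
Product: 5 tert-butyl N-[(2S,3R)-3-[(tert-butyldimethylsilyl)oxy]hept-6-en-2-yl]carbamate
Conditions: TBSCl, imidazole, DMF, rt
Reagents that add atoms: tert-butyldimethylsilyl chloride, CC(C)(C)[Si](C)(C)Cl
Why: Standard imidazole-promoted silylation of a secondary alcohol, which leaves the carbamate N–H alone and later keeps O3 from competing as a nucleophile in the ring closure.

Step 4
Reactants: 5 tert-butyl N-[(2S,3R)-3-[(tert-butyldimethylsilyl)oxy]hept-6-en-2-yl]carbamate; 6 allyl methyl carbonate
Product: 7 tert-butyl N-[(2S,3R,6E)-3-[(tert-butyldimethylsilyl)oxy]-8-[(methoxycarbonyl)oxy]oct-6-en-2-yl]carbamate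
Conditions: 6 (4 equiv), second-generation Hoveyda–Grubbs catalyst RuCl2(SIMes)(=CH-C6H4-2-OiPr) (5 mol%), CH2Cl2, 40 °C
Reagents that add atoms: none
Why: Olefin cross-metathesis of two unhindered terminal alkenes, driven by loss of ethylene and by the excess of the cheap carbonate, should give mainly the E-disubstituted alkene, with the minor Z-isomer and homodimers removed by chromatography.

Step 5
Reactants: 7 tert-butyl N-[(2S,3R,6E)-3-[(tert-butyldimethylsilyl)oxy]-8-[(methoxycarbonyl)oxy]oct-6-en-2-yl]carbamate
Product: 8 methyl (2E,6R,7S)-7-amino-6-[(tert-butyldimethylsilyl)oxy]oct-2-en-1-yl carbonate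
Conditions: TFA/CH2Cl2 (1:4), 0 °C; sat. aq NaHCO3; used at once
Reagents that add atoms: none
Why: Acidolysis of the tert-butyl carbamate, which a secondary tert-butyldimethylsilyl ether and a primary allylic carbonate should tolerate for a short time in the cold, with the free base released by the bicarbonate wash.

Step 6
Reactants: 8 methyl (2E,6R,7S)-7-amino-6-[(tert-butyldimethylsilyl)oxy]oct-2-en-1-yl carbonate
Product: 9 (2S,3R,6R)-3-[(tert-butyldimethylsilyl)oxy]-6-ethenyl-2-methylpiperidine
Conditions: [Ir(cod)Cl]2 (2 mol%), (Sa,S,S)-O,O'-(1,1'-binaphthyl-2,2'-diyl) N,N-bis[1-(2-methoxyphenyl)ethyl]phosphoramidite (4 mol%), TBD (8 mol%), THF, rt, 2 h; then 8 (0.05 M), THF, rt to 50 °C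
Reagents that add atoms: none
Why: The complex of monovalent iridium, cyclometalated at a ligand methyl group by the base, ionises the allylic carbonate with loss of CO2 and methoxide to an allyl complex of trivalent iridium spanning C6, C1' and C2', and the primary amine attacks the substituted terminus C6 from the face away from the metal; the closest known reaction type is the branched-selective iridium-phosphoramidite allylic amination in its intramolecular form, which is established for α-branched primary amines closing 2,6-disubstituted 2-vinylpiperidines. The piperidine closes in a 6-exo mode through N1–C6, whereas attack at C2' would need an eight-membered ring, so the tether and the metal both favour the branched product. The new stereocenter C6 is fixed by the ligand, which decides the allyl face held by iridium, and not by the resident centers C2 and C3; the (Sa,S,S) ligand is chosen to give 6R, the 2,6-trans ring that a chair-controlled or equilibrating closure would not favour. The step needs branched regioselectivity, catalyst-over-substrate diastereocontrol and N- over O-alkylation: the E-geometry of the carbonate gives a single syn-allyl complex, the silyl ether blocks O3, and the hindered secondary amine that forms should not undergo a second allylation.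

Step 7
Reactants: 9 (2S,3R,6R)-3-[(tert-butyldimethylsilyl)oxy]-6-ethenyl-2-methylpiperidine
Product: 10 tert-butyl (2S,3R,6R)-3-[(tert-butyldimethylsilyl)oxy]-6-ethenyl-2-methylpiperidine-1-carboxylate
Conditions: Boc2O (3 equiv), Et3N, THF, 60 °C
Reagents that add atoms: di-tert-butyl dicarbonate, CC(C)(C)OC(=O)OC(=O)OC(C)(C)C
Why: Carbamoylation of a secondary amine, planned with excess reagent and heat because nitrogen is flanked by two α-branches, which keeps nitrogen from binding ruthenium and from being acylated in the later esterification.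

Step 8
Reactants: 11 undec-10-enoic acid
Product: 12 dodec-11-en-2-one
Conditions: MeLi (2.1 equiv), Et2O, 0 °C to rt; inverse quench into ice-cold aq NH4Cl
Reagents that add atoms: methyllithium, [Li]C
Why: Addition of methyllithium to a lithium carboxylate is the classic one-step conversion of an acid into a methyl ketone, since the doubly lithiated adduct does not collapse to the ketone until hydrolysis and the inverse quench destroys residual MeLi first.

Step 9
Reactants: 10 tert-butyl (2S,3R,6R)-3-[(tert-butyldimethylsilyl)oxy]-6-ethenyl-2-methylpiperidine-1-carboxylate; 12 dodec-11-en-2-one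
Product: 13 tert-butyl (2S,3R,6R)-3-[(tert-butyldimethylsilyl)oxy]-2-methyl-6-[(1E)-11-oxododec-1-en-1-yl]piperidine-1-carboxylate
Conditions: 12 (3 equiv), second-generation Hoveyda–Grubbs catalyst RuCl2(SIMes)(=CH-C6H4-2-OiPr) (5 mol%), CH2Cl2, 40 °C
Reagents that add atoms: none
Why: Olefin cross-metathesis of a hindered, slowly dimerising allylic carbamate alkene with an excess of an unhindered terminal alkene should join C1' to C2' mainly as the E-alkene, whose geometry does not matter because it is hydrogenated next.

Step 10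
Reactants: 13 tert-butyl (2S,3R,6R)-3-[(tert-butyldimethylsilyl)oxy]-2-methyl-6-[(1E)-11-oxododec-1-en-1-yl]piperidine-1-carboxylate
Product: 14 tert-butyl (2S,3R,6S)-3-[(tert-butyldimethylsilyl)oxy]-2-methyl-6-(11-oxododecyl)piperidine-1-carboxylate
Conditions: H2 (1 atm), 10% Pd/C, EtOAc, rt
Reagents that add atoms: none
Why: Heterogeneous catalytic hydrogenation of a disubstituted alkene, to which ketone, carbamate and silyl ether are inert in ethyl acetate, touches no stereocenter (C6 changes from R to S only because the substituent priorities change).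

Step 11
Reactants: 14 tert-butyl (2S,3R,6S)-3-[(tert-butyldimethylsilyl)oxy]-2-methyl-6-(11-oxododecyl)piperidine-1-carboxylate
Product: 15 tert-butyl (2S,3R,6S)-3-hydroxy-2-methyl-6-(11-oxododecyl)piperidine-1-carboxylate
Conditions: Bu4NF, THF, rt
Reagents that add atoms: none
Why: Fluoride-mediated desilylation cleaves the Si–O bond while the carbamate and the methyl ketone are stable to Bu4NF at room temperature.

Step 12
Reactants: 16 ferulic acid
Product: 17 (2E)-3-(4-acetoxy-3-methoxyphenyl)prop-2-enoic acid
Conditions: Ac2O, 1 M aq NaOH, 0 °C; aq HCl to pH 2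
Reagents that add atoms: acetic anhydride, CC(=O)OC(C)=O
Why: Schotten–Baumann acetylation of the phenoxide in cold aqueous base leaves the carboxylate free, and masking the phenol prevents self-acylation in the esterification.

Step 13
Reactants: 15 tert-butyl (2S,3R,6S)-3-hydroxy-2-methyl-6-(11-oxododecyl)piperidine-1-carboxylate; 17 (2E)-3-(4-acetoxy-3-methoxyphenyl)prop-2-enoic acid
Product: 18 tert-butyl (2S,3R,6S)-3-{[(2E)-3-(4-acetoxy-3-methoxyphenyl)prop-2-enoyl]oxy}-2-methyl-6-(11-oxododecyl)piperidine-1-carboxylate
Conditions: 17 (2 equiv), DCC, DMAP (cat.), CH2Cl2, 0 °C to rt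
Reagents that add atoms: none
Why: Steglich esterification, in which DCC activates the cinnamic acid and DMAP transfers the acyl group to the secondary alcohol with retention at C3, nitrogen being blocked as its carbamate.

Step 14
Reactants: 18 tert-butyl (2S,3R,6S)-3-{[(2E)-3-(4-acetoxy-3-methoxyphenyl)prop-2-enoyl]oxy}-2-methyl-6-(11-oxododecyl)piperidine-1-carboxylate
Product: 19 tert-butyl (2S,3R,6S)-3-{[(2E)-3-(4-hydroxy-3-methoxyphenyl)prop-2-enoyl]oxy}-2-methyl-6-(11-oxododecyl)piperidine-1-carboxylate
Conditions: pyrrolidine (3 equiv), CH2Cl2, 0 °C to rt; aq NH4Cl wash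
Reagents that add atoms: none
Why: Aminolysis of the aryl acetate, an activated ester, by pyrrolidine should be far faster than attack on the conjugated alkyl cinnamate or conjugate addition, a selectivity that is standard for acetyl-protected feruloyl esters.

Step 15
Reactants: 19 tert-butyl (2S,3R,6S)-3-{[(2E)-3-(4-hydroxy-3-methoxyphenyl)prop-2-enoyl]oxy}-2-methyl-6-(11-oxododecyl)piperidine-1-carboxylate
Product: 20 (2S,3R,6S)-2-methyl-6-(11-oxododecyl)piperidin-3-yl (2E)-3-(4-hydroxy-3-methoxyphenyl)prop-2-enoate
Conditions: TFA/CH2Cl2 (1:4), 0 °C; cold sat. aq NaHCO3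
Reagents that add atoms: none
Why: Acidolysis of the tert-butyl carbamate frees the ring nitrogen, while the cinnamate ester, phenol and ketone are stable to TFA and a cold bicarbonate work-up should give the free base without acyl migration.

**Compound list**

1 | tert-butyl N-[(2S)-1-[methoxy(methyl)amino]-1-oxopropan-2-yl]carbamate (Boc-L-alanine N-methoxy-N-methylamide) | C[C@H](NC(=O)OC(C)(C)C)C(=O)N(C)OC | starting material
2 | but-3-enylmagnesium bromide | C=CCC[Mg]Br | starting material
3 | tert-butyl N-[(2S)-3-oxohept-6-en-2-yl]carbamate | C[C@H](NC(=O)OC(C)(C)C)C(=O)CCC=C | intermediate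
4 | tert-butyl N-[(2S,3R)-3-hydroxyhept-6-en-2-yl]carbamate | C[C@H](NC(=O)OC(C)(C)C)[C@H](O)CCC=C | intermediate
5 | tert-butyl N-[(2S,3R)-3-[(tert-butyldimethylsilyl)oxy]hept-6-en-2-yl]carbamate | C[C@H](NC(=O)OC(C)(C)C)[C@H](O[Si](C)(C)C(C)(C)C)CCC=C | intermediate
6 | allyl methyl carbonate | C=CCOC(=O)OC | starting material
7 | tert-butyl N-[(2S,3R,6E)-3-[(tert-butyldimethylsilyl)oxy]-8-[(methoxycarbonyl)oxy]oct-6-en-2-yl]carbamate | C[C@H](NC(=O)OC(C)(C)C)[C@H](O[Si](C)(C)C(C)(C)C)CC/C=C/COC(=O)OC | intermediate
8 | methyl (2E,6R,7S)-7-amino-6-[(tert-butyldimethylsilyl)oxy]oct-2-en-1-yl carbonate | C[C@H](N)[C@H](O[Si](C)(C)C(C)(C)C)CC/C=C/COC(=O)OC | intermediate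
9 | (2S,3R,6R)-3-[(tert-butyldimethylsilyl)oxy]-6-ethenyl-2-methylpiperidine | CC(C)(C)[Si](C)(C)O[C@@H]1CC[C@H](C=C)N[C@H]1C | intermediate
10 | tert-butyl (2S,3R,6R)-3-[(tert-butyldimethylsilyl)oxy]-6-ethenyl-2-methylpiperidine-1-carboxylate | CC(C)(C)[Si](C)(C)O[C@@H]1CC[C@H](C=C)N(C(=O)OC(C)(C)C)[C@H]1C | intermediate
11 | undec-10-enoic acid | C=CCCCCCCCCC(=O)O | starting material
12 | dodec-11-en-2-one | C=CCCCCCCCCC(C)=O | intermediate
13 | tert-butyl (2S,3R,6R)-3-[(tert-butyldimethylsilyl)oxy]-2-methyl-6-[(1E)-11-oxododec-1-en-1-yl]piperidine-1-carboxylate | CC(C)(C)[Si](C)(C)O[C@@H]1CC[C@H](/C=C/CCCCCCCCC(C)=O)N(C(=O)OC(C)(C)C)[C@H]1C | intermediate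
14 | tert-butyl (2S,3R,6S)-3-[(tert-butyldimethylsilyl)oxy]-2-methyl-6-(11-oxododecyl)piperidine-1-carboxylate | CC(C)(C)[Si](C)(C)O[C@@H]1CC[C@H](CCCCCCCCCCC(C)=O)N(C(=O)OC(C)(C)C)[C@H]1C | intermediate
15 | tert-butyl (2S,3R,6S)-3-hydroxy-2-methyl-6-(11-oxododecyl)piperidine-1-carboxylate | O[C@@H]1CC[C@H](CCCCCCCCCCC(C)=O)N(C(=O)OC(C)(C)C)[C@H]1C | intermediate
16 | ferulic acid, (2E)-3-(4-hydroxy-3-methoxyphenyl)prop-2-enoic acid | COc1cc(/C=C/C(=O)O)ccc1O | starting material
17 | (2E)-3-(4-acetoxy-3-methoxyphenyl)prop-2-enoic acid | COc1cc(/C=C/C(=O)O)ccc1OC(C)=O | intermediate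
18 | tert-butyl (2S,3R,6S)-3-{[(2E)-3-(4-acetoxy-3-methoxyphenyl)prop-2-enoyl]oxy}-2-methyl-6-(11-oxododecyl)piperidine-1-carboxylate | COc1cc(/C=C/C(=O)O[C@@H]2CC[C@H](CCCCCCCCCCC(C)=O)N(C(=O)OC(C)(C)C)[C@H]2C)ccc1OC(C)=O | intermediate
19 | tert-butyl (2S,3R,6S)-3-{[(2E)-3-(4-hydroxy-3-methoxyphenyl)prop-2-enoyl]oxy}-2-methyl-6-(11-oxododecyl)piperidine-1-carboxylate | COc1cc(/C=C/C(=O)O[C@@H]2CC[C@H](CCCCCCCCCCC(C)=O)N(C(=O)OC(C)(C)C)[C@H]2C)ccc1O | intermediate
20 | (2S,3R,6S)-2-methyl-6-(11-oxododecyl)piperidin-3-yl (2E)-3-(4-hydroxy-3-methoxyphenyl)prop-2-enoate | COc1cc(/C=C/C(=O)O[C@@H]2CC[C@H](CCCCCCCCCCC(C)=O)N[C@H]2C)ccc1O | target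

**Step count**

Total: 15 steps. Longest linear sequence: 13 steps (steps 1 to 7, 9 to 11 and 13 to 15); steps 8 and 12 prepare the two side fragments.

**Steps most likely to fail**

Step 6. The catalyst may fail to override the ring's own preference, giving poor facial selectivity at C6, or the primary amine may be lost to acyl transfer from the carbonate before ionisation. The fallback sets out from 5 and comes back at 10; it still closes the ring at N1–C6 but sets C6 afterwards by substrate control. Hydroboration of 5 with 9-BBN and oxidation (H2O2, NaOH) should give the primary alcohol tert-butyl N-[(2S,3R)-3-[(tert-butyldimethylsilyl)oxy]-7-hydroxyheptan-2-yl]carbamate F1. MsCl and Et3N convert it into (5R,6S)-6-[(tert-butoxycarbonyl)amino]-5-[(tert-butyldimethylsilyl)oxy]heptyl methanesulfonate F2. KOtBu in THF then closes the ring by N-alkylation of the carbamate anion to tert-butyl (2S,3R)-3-[(tert-butyldimethylsilyl)oxy]-2-methylpiperidine-1-carboxylate F3. Lithiation with s-BuLi and TMEDA in Et2O at −78 °C removes the equatorial C6 hydrogen while the C2 methyl sits axial to avoid allylic strain with the carbamate. A DMF quench should therefore give the 2,6-trans aldehyde tert-butyl (2S,3R,6R)-3-[(tert-butyldimethylsilyl)oxy]-6-formyl-2-methylpiperidine-1-carboxylate F4. Wittig methylenation (Ph3P=CH2 from Ph3PCH3Br and KN(SiMe3)2, THF, −78 to 0 °C) turns it into 10.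

Step 4. E-selectivity may be incomplete and homodimers may form; any Z-carbonate carried forward gives a different allyl complex in step 6 and erodes its selectivity. The fallback sets out from 5 and comes back at 7. Cross-metathesis of 5 with methyl acrylate under the same ruthenium catalyst, which is reliably E-selective, should give methyl (2E,6R,7S)-7-[(tert-butoxycarbonyl)amino]-6-[(tert-butyldimethylsilyl)oxy]oct-2-enoate F5. Reduction with iBu2AlH in CH2Cl2 at −78 °C gives the allylic alcohol tert-butyl N-[(2S,3R,6E)-3-[(tert-butyldimethylsilyl)oxy]-8-hydroxyoct-6-en-2-yl]carbamate F6. Methyl chloroformate and pyridine then give 7 as the E-isomer only.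

Step 13. Acyl transfer to the hindered C3 hydroxyl may be slow, so that the activated acid rearranges to the N-acylurea or the aryl acetate passes its acetyl group to O3. The fallback sets out from 15 and comes back at 18. Compound 15 is first esterified with the small, reactive diethylphosphonoacetic acid (DCC, cat. DMAP, CH2Cl2) to tert-butyl (2S,3R,6S)-3-{[2-(diethoxyphosphoryl)acetyl]oxy}-2-methyl-6-(11-oxododecyl)piperidine-1-carboxylate F7. A Horner–Wadsworth–Emmons reaction with 4-acetoxy-3-methoxybenzaldehyde (LiCl, DBU, MeCN, rt) then builds the E-cinnamate on the ester already in place and gives 18; the aldehyde should react well ahead of the remote methyl ketone.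

**Further compounds**

F1 | step 6 | tert-butyl N-[(2S,3R)-3-[(tert-butyldimethylsilyl)oxy]-7-hydroxyheptan-2-yl]carbamate | C[C@H](NC(=O)OC(C)(C)C)[C@H](O[Si](C)(C)C(C)(C)C)CCCCO
F2 | step 6 | (5R,6S)-6-[(tert-butoxycarbonyl)amino]-5-[(tert-butyldimethylsilyl)oxy]heptyl methanesulfonate | C[C@H](NC(=O)OC(C)(C)C)[C@H](O[Si](C)(C)C(C)(C)C)CCCCOS(C)(=O)=O
F3 | step 6 | tert-butyl (2S,3R)-3-[(tert-butyldimethylsilyl)oxy]-2-methylpiperidine-1-carboxylate | CC(C)(C)[Si](C)(C)O[C@@H]1CCCN(C(=O)OC(C)(C)C)[C@H]1C
F4 | step 6 | tert-butyl (2S,3R,6R)-3-[(tert-butyldimethylsilyl)oxy]-6-formyl-2-methylpiperidine-1-carboxylate | CC(C)(C)[Si](C)(C)O[C@@H]1CC[C@H](C=O)N(C(=O)OC(C)(C)C)[C@H]1C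
F5 | step 4 | methyl (2E,6R,7S)-7-[(tert-butoxycarbonyl)amino]-6-[(tert-butyldimethylsilyl)oxy]oct-2-enoate | C[C@H](NC(=O)OC(C)(C)C)[C@H](O[Si](C)(C)C(C)(C)C)CC/C=C/C(=O)OC
F6 | step 4 | tert-butyl N-[(2S,3R,6E)-3-[(tert-butyldimethylsilyl)oxy]-8-hydroxyoct-6-en-2-yl]carbamate | C[C@H](NC(=O)OC(C)(C)C)[C@H](O[Si](C)(C)C(C)(C)C)CC/C=C/CO
F7 | step 13 | tert-butyl (2S,3R,6S)-3-{[2-(diethoxyphosphoryl)acetyl]oxy}-2-methyl-6-(11-oxododecyl)piperidine-1-carboxylate | CCOP(=O)(OCC)CC(=O)O[C@@H]1CC[C@H](CCCCCCCCCCC(C)=O)N(C(=O)OC(C)(C)C)[C@H]1C
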